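The chemist who ran the zeta flask opened the meeting by tabling the recipe, the readings and the questions.

the same everywhere: left-handed substrate 0.80 M; right-handed substrate 0.80 M; precatalyst 1.6 mM
- zeta: coupling partner 2.4 M; the very flask that is asked about, followed so far
- flask: coupling partner 2.40 M; time 4.0 h

zeta run (percent of the left-handed substrate and right-handed substrate together charged)

| time / min | left-handed product / % | left-handed substrate / % |
|---|---|---|
| 12.0 | 4.2 | 46.4 |
| 20.0 | 9.5 | 41.4 |
| 30.0 | 17.8 | 35.9 |
| 50.0 | 33.3 | 23.3 |
| 80.0 | 49.2 | 13.3 |
| 150 | 61.5 | 1.9 |

(scatter of a reading: 0.5 percentage points)

- catalyst is single-handed; left-handed substrate and right-handed substrate are mirror images of each other, charged as a racemate, each of them at the stated concentration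
- removed left-handed product is counted in
- the analysis behind the earlier runs scatters by 0.5 percentage points, standard deviation
- additions bring no volume worth counting

- Sunday's: at 4.0 h take out 90% of the left-handed product then present, then wait 4.0 h
- Friday's: change nothing and wait 4.0 h more
- Saturday's: at 4.0 h add precatalyst, 100% of the amount charged, then wait 4.0 h

* left-handed product, in percent of the left-handed substrate and right-handed substrate together first charged, at 4.0 h
* what to do for the largest gain in left-handed product; "none" if nothing gains more than 2 percentage points (Sunday's / Friday's / Saturday's / none)
* left-handed product present, with what was taken out counted in, in percent of the left-handed substrate and right-handed substrate together first charged, after Friday's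
* left-handed product present, with what was taken out counted in, in percent of the left-handed substrate and right-handed substrate together first charged, after Saturday's

She reported that at 150 min left-handed product and left-handed substrate together stood 13 percentage points above the left-handed charge, so right-handed substrate had been turning into left-handed (racemization).

The analyst then offered a reckoning of his own. Suppose the turning keeps the mirror pair about even. Then the substrate consumed, both hands counted, is what is missing once the left-handed reading is doubled. At 150 min, product over substrate consumed reads 63.9%. He named this the left share, the selectivity of a dynamic kinetic resolution. It reads 62.4% at 50.0 min and 67.0% at 80.0 min, so he saw no collapse in it. The rest of the consumed substrate, he argued, must go somewhere unmeasured.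

On his count, 3.80% of the substrate remained at 150 min, worth 2.4 points of product, and he expected that remainder to shrink further by 4.0 h. He therefore committed to about 63.9% at 4.0 h, the left share of the whole charge, and expected no option to clear the margin.

The forecast was read into the minutes: 63.6% at 4.0 h, 64% after Friday's, 78% after Saturday's, and Saturday's as best. Its maker held that racemization had died near 80.0 min with right-handed substrate in stock, and that “Fresh precatalyst should restart racemization”. The two parted on that stock.

The flask gives 65.1% at 4.0 h, 65.7% after Friday's and 65.7% after Saturday's. Each option gains 0.56 points, less than the margin, so the answer is none.

    left-handed substrate ⇌ right-handed substrate (k = 0.00166 /s)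
    coupling partner + catalyst + right-handed substrate → catalyst + right-handed product (k = 0.190 /M²/s)
    precatalyst → catalyst (k = 2.22 × 10⁻⁴ /s)
    coupling partner + catalyst + left-handed substrate → catalyst + left-handed product (k = 0.386 /M²/s)

The main reason left-handed product stands at 65.1% is the coupling of right-handed substrate into right-handed product: the run without that step gives 96.4%. The left share of 63.9% leaves 36.1% of the consumed substrate for right-handed product, which stands in the flask at 34.0% of the charge at 4.0 h. In a neighbouring flask charged with 0.60 M of coupling partner, that charge can consume 37.5% of the substrate, so the left share gives 24.0%. The computed result in that flask at 4.0 h is 24.9%, with the coupling partner, the limiting reagent, down to 0.61% of its own charge.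

(Readings and results were computed for substances that don't exist; noise was put on by code.)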